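**Plan**

- Retrosynthesis: the free 5-OH and 3'-OH are traced back to a 5-O-methyl ether and a 3'-O-benzyl ether, the C3–O bond is cut back to C3–H, and the ring B C3'–O bond is cut back to a C–H bond. This leaves nobiletin.
- Enabling feature: ring A (C5 to C8 all oxygenated), ring C and the two ring B methoxy groups of the target are already those of nobiletin. Ring B of nobiletin has one C–H (C5' in nobiletin, C3' in the target) whose only neighbour is the 4'-methoxy oxygen, whereas C2'–H, C6'–H and C3–H are shielded by the chromone.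
- Forward: no ring is formed. The C3'–O bond is made first by C–H borylation and oxidation, the new phenol is benzylated, the C3–O bond follows by lithiation, borate trapping and peroxide oxidation, and BCl3 then frees 3'-OH and 5-OH in one operation.
- Stereochemistry: the target has no stereocentre, so none has to be set.

Key step: step 1

Remark: ring B positions are given in nobiletin numbering in step 1 (new oxygen at C5') and in target numbering afterwards (the same carbon is C3'). Commercial LDA solution is assumed.

**Step 1**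
Reactants: 1 nobiletin; 2 bis(pinacolato)diboron
Product: 4 2-(3-hydroxy-4,5-dimethoxyphenyl)-5,6,7,8-tetramethoxychromen-4-one, via pinacol arylboronate 3 (not isolated)
Conditions: [Ir(OMe)(cod)]2 (3 mol %), 3,4,7,8-tetramethyl-1,10-phenanthroline (6 mol %), B2pin2 (1.5 equiv), THF, 80 °C; then NaBO3·4H2O, THF/H2O, rt
Reagents that add atoms: sodium perborate tetrahydrate (NaBO3·4H2O), [Na+].[Na+].O[B-]1(O)OO[B-](O)(O)OO1 (supplies the phenol oxygen)
Why: [Ir(OMe)(cod)]2, the phenanthroline and B2pin2 should form a trivalent iridium tris(boryl) complex that cleaves an arene C–H bond by oxidative addition and releases boronate 3 by C–B reductive elimination, after which perborate adds to boron, the aryl group migrates from boron to oxygen and hydrolysis gives the phenol. This is the known sterically governed iridium-catalysed arene C–H borylation with one-flask boronate oxidation, applied here to a flavone. No ring is closed and no stereocentre is formed. The step needs site selectivity among four sp2 C–H bonds: C3–H and C2'–H are each flanked by two substituents, C6'–H lies ortho to the bulky chromone, and only C5'–H has a single small methoxy neighbour, which is an ortho group this catalyst tolerates and which also acidifies that C–H bond. A second borylation is blocked because every remaining C–H bond is then doubly flanked. NaBO3 is preferred to alkaline H2O2 so that the chromone enone is not attacked.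

**Step 2**
Reactants: 4 2-(3-hydroxy-4,5-dimethoxyphenyl)-5,6,7,8-tetramethoxychromen-4-one; 5 benzyl bromide
Product: 6 2-(3-benzyloxy-4,5-dimethoxyphenyl)-5,6,7,8-tetramethoxychromen-4-one
Conditions: BnBr, K2CO3, DMF, rt
Reagents that add atoms: benzyl bromide 5, BrCc1ccccc1
Why: Williamson ether synthesis on the only OH group should be clean, and the benzyl ether keeps the phenol from quenching LDA in step 3 and leaves again in step 4.

**Step 3**
Reactants: 6 2-(3-benzyloxy-4,5-dimethoxyphenyl)-5,6,7,8-tetramethoxychromen-4-one; 7 trimethyl borate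
Product: 10 2-(3-benzyloxy-4,5-dimethoxyphenyl)-3-hydroxy-5,6,7,8-tetramethoxychromen-4-one, via 3-lithioflavone 8 (not isolated), via lithium trimethoxyborate 9 (not isolated)
Conditions: LiN(iPr)2 (LDA), THF, −78 °C; B(OMe)3, −78 → 0 °C; AcOH, 30% aq. H2O2, 0 °C → rt
Reagents that add atoms: hydrogen peroxide, OO (supplies the C3 oxygen)
Why: Directed deprotonation of the flavone C3–H by LDA (the only acidic sp2 C–H, with lithium held by the C4 carbonyl oxygen), borate trapping and boronate oxidation by 1,2-migration from boron to oxygen is an established route from 5-methoxyflavones to flavonols, and the benzyl and methyl ethers are inert to it.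

**Step 4**
Reactants: 10 2-(3-benzyloxy-4,5-dimethoxyphenyl)-3-hydroxy-5,6,7,8-tetramethoxychromen-4-one
Product: 13 3-demethyldigicitrin (3,5-dihydroxy-2-(3-hydroxy-4,5-dimethoxyphenyl)-6,7,8-trimethoxychromen-4-one), via debenzylated bis(dichloroboryl) ester 11 (not isolated), via tris(dichloroboryl) ester 12 (not isolated)
Conditions: BCl3 (5 equiv), C6HMe5 (3 equiv), CH2Cl2, −78 → 0 °C; MeOH, then 1 M aq. HCl
Reagents that add atoms: none
Why: BCl3-mediated ether cleavage should remove the aryl benzyl ether at −78 °C, with pentamethylbenzene trapping the benzyl cation by Friedel–Crafts alkylation, and on warming should remove only the 5-O-methyl group through the six-membered boron chelate with the C4 carbonyl (chelation-controlled peri-demethylation), since the other five methoxy groups have no such chelate.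

**Compound list**

1 | nobiletin, 2-(3,4-dimethoxyphenyl)-5,6,7,8-tetramethoxychromen-4-one | COc1ccc(-c2cc(=O)c3c(OC)c(OC)c(OC)c(OC)c3o2)cc1OC | starting material
2 | bis(pinacolato)diboron | CC1(C)OB(OC1(C)C)B1OC(C)(C)C(C)(C)O1 | starting material
3 | 2-[3,4-dimethoxy-5-(4,4,5,5-tetramethyl-1,3,2-dioxaborolan-2-yl)phenyl]-5,6,7,8-tetramethoxychromen-4-one | COc1cc(-c2cc(=O)c3c(OC)c(OC)c(OC)c(OC)c3o2)cc(B2OC(C)(C)C(C)(C)O2)c1OC | intermediate (not isolated)
4 | 2-(3-hydroxy-4,5-dimethoxyphenyl)-5,6,7,8-tetramethoxychromen-4-one | COc1cc(-c2cc(=O)c3c(OC)c(OC)c(OC)c(OC)c3o2)cc(O)c1OC | intermediate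
5 | benzyl bromide | BrCc1ccccc1 | starting material
6 | 2-(3-benzyloxy-4,5-dimethoxyphenyl)-5,6,7,8-tetramethoxychromen-4-one | COc1cc(-c2cc(=O)c3c(OC)c(OC)c(OC)c(OC)c3o2)cc(OCc2ccccc2)c1OC | intermediate
7 | trimethyl borate | COB(OC)OC | starting material
8 | 2-(3-benzyloxy-4,5-dimethoxyphenyl)-3-lithio-5,6,7,8-tetramethoxychromen-4-one | COc1cc(-c2oc3c(OC)c(OC)c(OC)c(OC)c3c(=O)c2[Li])cc(OCc2ccccc2)c1OC | intermediate (not isolated)
9 | lithium [2-(3-benzyloxy-4,5-dimethoxyphenyl)-5,6,7,8-tetramethoxy-4-oxochromen-3-yl]trimethoxyborate | [Li+].COc1cc(-c2oc3c(OC)c(OC)c(OC)c(OC)c3c(=O)c2[B-](OC)(OC)OC)cc(OCc2ccccc2)c1OC | intermediate (not isolated)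
10 | 2-(3-benzyloxy-4,5-dimethoxyphenyl)-3-hydroxy-5,6,7,8-tetramethoxychromen-4-one | COc1cc(-c2oc3c(OC)c(OC)c(OC)c(OC)c3c(=O)c2O)cc(OCc2ccccc2)c1OC | intermediate
11 | 3-O,3'-O-bis(dichloroboryl) ester of 3-hydroxy-2-(3-hydroxy-4,5-dimethoxyphenyl)-5,6,7,8-tetramethoxychromen-4-one (drawn unchelated) | COc1cc(-c2oc3c(OC)c(OC)c(OC)c(OC)c3c(=O)c2OB(Cl)Cl)cc(OB(Cl)Cl)c1OC | intermediate (not isolated)
12 | 3-O,5-O,3'-O-tris(dichloroboryl) ester of 3-demethyldigicitrin (drawn unchelated) | COc1cc(-c2oc3c(OC)c(OC)c(OC)c(OB(Cl)Cl)c3c(=O)c2OB(Cl)Cl)cc(OB(Cl)Cl)c1OC | intermediate (not isolated)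
13 | 3-demethyldigicitrin, 3,5-dihydroxy-2-(3-hydroxy-4,5-dimethoxyphenyl)-6,7,8-trimethoxychromen-4-one | COc1cc(-c2oc3c(OC)c(OC)c(OC)c(O)c3c(=O)c2O)cc(O)c1OC | target

**Count**

Total steps: 4. Longest linear sequence: 4 steps (from nobiletin).

**Steps most likely to fail**

1. Step 1. C–H activation next to the methoxy group may be sluggish on this electron-rich, 1,2,4-trisubstituted ring, or may drift to C6'–H, so that conversion stalls or the boron ends up at the wrong carbon. The fallback sets out from nobiletin 1 and comes back at benzyl ether 6. Alkaline fission of 1 (KOH, aq. EtOH, reflux; hydroxide addition at C2, ring opening and retro-Claisen cleavage) should give 2'-hydroxy-3',4',5',6'-tetramethoxyacetophenone F1 beside veratric acid. Claisen–Schmidt condensation of F1 with purchased 3-benzyloxy-4,5-dimethoxybenzaldehyde F2 (KOH, EtOH, rt) should give (E)-3-(3-benzyloxy-4,5-dimethoxyphenyl)-1-(2-hydroxy-3,4,5,6-tetramethoxyphenyl)prop-2-en-1-one F3. Oxidative cyclisation of F3 with I2 (cat.) in DMSO at 120 °C should give 6. Here the ring B oxygen pattern is bought and ring C is rebuilt, so no C–H functionalisation is needed.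

2. Step 4. Demethylation may run on past the 5-position to the crowded 6- or 4'-methoxy groups, or the peri-demethylation may stall because the C4 carbonyl is already tied up by the 3-O-boron chelate. The fallback sets out from 10 and comes back at 13. Hydrogenolysis (H2, 10% Pd/C, EtOAc/MeOH, rt) should give 3-hydroxy-2-(3-hydroxy-4,5-dimethoxyphenyl)-5,6,7,8-tetramethoxychromen-4-one F4 without any Lewis acid. Heating F4 with concentrated HCl in EtOH, the Brønsted-acid solvolysis that removes only the 5-O-methyl group of citrus polymethoxyflavones, should then give 13.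

3. Step 3. The 3-lithio species may open by β-elimination of the ring phenoxide to an ynone before it is trapped, or deprotonation may be incomplete, and the boronate may be lost by protodeboronation on acidification. The fallback sets out from 6 and comes back at 10. Dimethyldioxirane in acetone/CH2Cl2 at 0 °C should epoxidise the enol-ether-like C2=C3 bond to racemic 2-(3-benzyloxy-4,5-dimethoxyphenyl)-2,3-epoxy-5,6,7,8-tetramethoxychroman-4-one F5. The benzylic C–H bonds should react more slowly at this temperature. Catalytic TsOH in CH2Cl2 should then open the epoxide at C2 and tautomerise the product to flavonol 10. No carbanion is involved.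

**Further compounds**

F1 | step 1 | 2'-hydroxy-3',4',5',6'-tetramethoxyacetophenone | CC(=O)c1c(O)c(OC)c(OC)c(OC)c1OC
F2 | step 1 | 3-benzyloxy-4,5-dimethoxybenzaldehyde (purchased) | COc1cc(C=O)cc(OCc2ccccc2)c1OC
F3 | step 1 | (E)-3-(3-benzyloxy-4,5-dimethoxyphenyl)-1-(2-hydroxy-3,4,5,6-tetramethoxyphenyl)prop-2-en-1-one | COc1cc(/C=C/C(=O)c2c(O)c(OC)c(OC)c(OC)c2OC)cc(OCc2ccccc2)c1OC
F4 | step 4 | 3-hydroxy-2-(3-hydroxy-4,5-dimethoxyphenyl)-5,6,7,8-tetramethoxychromen-4-one | COc1cc(-c2oc3c(OC)c(OC)c(OC)c(OC)c3c(=O)c2O)cc(O)c1OC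
F5 | step 3 | 2-(3-benzyloxy-4,5-dimethoxyphenyl)-2,3-epoxy-5,6,7,8-tetramethoxychroman-4-one (racemic, one enantiomer drawn) | COc1cc([C@]23O[C@H]2C(=O)c2c(OC)c(OC)c(OC)c(OC)c2O3)cc(OCc2ccccc2)c1OC
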